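The runs were computed with made-up constants; noise was put on by code.

Work with the fraction left.

| setting | oak | alder | Monday's | Friday's | Thursday's | Saturday's |
|---|---|---|---|---|---|---|
| starting material | 0.050 M | 0.050 M | 0.050 M | 0.050 M | 0.050 M | 0.050 M |
| free enzyme | 7 µM | 11 µM | 5.0 µM | 5.0 µM | 5.0 µM | 5.0 µM |
| temperature | −5 °C | 30 °C | 0 °C | 20 °C | 60 °C | 40 °C |
| remark | run made earlier | run made earlier |  |  |  |  |
| time |  |  | 40 h | 40 h | 40 h | 40 h |

| run | time / h | target / % | starting material / % |
|---|---|---|---|
| oak | 3.00 | 5.2 | 91.5 |
| oak | 6.00 | 9.9 | 84.1 |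
| oak | 10.0 | 15.1 | 75.7 |
| oak | 15.0 | 21.4 | 66.6 |
| oak | 20.0 | 27.8 | 59.3 |
| oak | 25.0 | 32.5 | 53.1 |
| alder | 0.417 | 7.3 | 86.0 |
| alder | 0.667 | 9.8 | 78.7 |
| alder | 0.833 | 13.3 | 75.2 |
| alder | 1.33 | 19.0 | 63.7 |
| alder | 2.50 | 30.8 | 47.1 |
| alder | 3.00 | 34.3 | 40.9 |
| alder | 6.00 | 46.0 | 22.6 |

(each reading ± 0.5 percentage points)

* the flask that comes out highest in amount of target, in percent of the starting material charged, or "all alike" when all lie within 1.5 percentage points (Monday's / Friday's / Thursday's / Saturday's / all alike)
* target at the end, in percent of the starting material charged, Monday's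
* target at the end, in percent of the starting material charged, Friday's
* target at the end, in percent of the starting material charged, Thursday's
* target at the end, in percent of the starting material charged, Saturday's

- a species is counted by the starting material in it: one homo dimer counts as two
- the numbers in the tables scatter with a standard deviation of 0.5 percentage points
- steps under discussion: target + free enzyme <-> isomer of the product + free enzyme; 2 starting material -> homo dimer; starting material -> uncatalysed product; free enzyme -> unfolded enzyme; starting material + free enzyme -> target + free enzyme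

Call the fraction of starting material left a. My reckoning, for Friday's, supposes an enzyme that lasts and lets a fall by a catalysed term k·a and a homo dimer term q·a². Both constants are in 1/h, and their ratio ρ = k/q is the share number, a selectivity factor. Dividing the two rates gives target as a fraction of the charge, P = ρ·ln((ρ+1)/(ρ+a)), so you need ρ and a.

Which givens must be good? The scatter of 0.5 percentage points sits on the 14 points of material missing at oak's last reading, and ρ is read as target over missing material times the mean of a, so that scatter enters ρ through the missing material. The enzyme charge enters directly, since I take ρ proportional to it. Temperature must be bridged, and oak and alder bracket Friday's.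

Now the numbers. The last readings give ρ = 1.73 for oak and 0.898 for alder, or 0.247 µM⁻¹ and 0.0816 µM⁻¹. Interpolating the logarithm in temperature gives Friday's ρ = 0.560. The same bridge for k, from oak's last reading and alder's at 2.50 h, gives 0.0450 h⁻¹. Then a = 6.62% at 40 h and P = 51.1%.

The forecast says Friday's, with 39.5% for Monday's, 49% for Friday's, 5% for Thursday's and 26% for Saturday's. Its Friday's value lies below mine, and of Thursday's and Saturday's it says: “Those two are the least certain”.

Monday's gives 39.7%, Friday's 46.6%, Thursday's 0.0216% and Saturday's 5.92% of target, with Friday's highest.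

    target + free enzyme ⇌ isomer of the product + free enzyme, rate k1*[free enzyme]*[target] forward; the back reaction follows from the equilibrium constant (K = 0.850, k = 5.78 L mol⁻¹ min⁻¹, Ea = 37.0 kJ mol⁻¹, ΔH = −11.0 kJ mol⁻¹)
    2 starting material → homo dimer (k = 0.0135 L mol⁻¹ min⁻¹, Ea = 53.0 kJ mol⁻¹)
    starting material → uncatalysed product (k = 6.67 × 10⁻⁵ min⁻¹, Ea = 105 kJ mol⁻¹)
    free enzyme → unfolded enzyme (k = 1.69 × 10⁻⁵ min⁻¹, Ea = 288 kJ mol⁻¹)
    starting material + free enzyme → target + free enzyme, rate k5*[starting material]^1.5*[free enzyme]/(1 + ([starting material]/Kh5)^1.5) (0.0556 M, k = 1420 L¹·⁵ mol⁻¹·⁵ min⁻¹, Ea = 37.0 kJ mol⁻¹)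
    (constants at 20 °C)

With the 7.6% of starting material left in Friday's, ρ gives 50.2%, against 46.6% of target beside 2.35% of isomer of the product. Monday's ρ = 1.05 with 34% left gives 40.8%, against 39.7%. From the coldest to the hottest flask, unfolding of free enzyme speeds up by 8.3 × 10⁹, far more than the turning of starting material into target at 19. Friday's keeps 96.0% of its charged enzyme free at 40.0 h, while Saturday's has 0% free at 20.0 h, with its target standing at 5.92%.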